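The data come from a simulation with constants of no real substance, noise included.

The trap is to read a fixed-time amount of an intermediate like an initial rate, where hotter means more.

in all of them: starting material 0.61 M

| flask | reagent | temperature | remark | time |
|---|---|---|---|---|
| eta | 0.34 M | 60 °C | run made earlier |  |
| zeta | 0.50 M | 82 °C | run made earlier |  |
| Saturday's | 0.671 M | 90 °C |  | 20 min |
| Sunday's | 0.671 M | 70 °C |  | 20 min |
| Tuesday's | 0.671 M | 50 °C |  | 20 min |

| eta: time / min | eta: mono adduct / % | zeta: time / min | zeta: mono adduct / % |
|---|---|---|---|
| 6.00 | 4.0 | 1.33 | 8.2 |
| 12.0 | 5.2 | 2.50 | 12.3 |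
| 20.0 | 5.7 | 5.00 | 13.0 |
| 40.0 | 6.6 | 8.00 | 11.8 |
| 60.0 | 4.7 | 15.0 | 10.4 |

(scatter of a reading: 0.5 percentage points)
- which flask leads in amount of mono adduct, in percent of the starting material charged ("all alike" within 1.5 percentage points) (Saturday's / Sunday's / Tuesday's / all alike)
- how much mono adduct is there at the end, in percent of the starting material charged: Saturday's
- how much mono adduct is there at the end, in percent of the starting material charged: Sunday's
- how much mono adduct is there at the end, in percent of the starting material charged: Tuesday's
- in percentages every species weighs as the starting material in it: one side product counts as two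
- what may be going on: starting material + reagent -> mono adduct + released group; reagent + mono adduct -> double product + released group; reagent + double product -> tris adduct + released group; mono adduct <-> isomer of the product; starting material + mono adduct -> side product

Starting material and reagent make mono adduct, and reagent and starting material use it up, so the amount rises, peaks and falls. What you need is where the stop stands against the peak time, and you reckon that in powers of ten. Two extremes are easy. A flask stopped long before its peak holds less than its peak height, and one stopped long after holds what the tail has kept.

Eta's highest reading is 6.6 % at 40.0 min, and zeta's is 13.0 % at 5.00 min. In my own rough pseudo-first-order reckoning, with reagent taken as constant, I assume that the peak comes at a fixed [B] times time for each temperature: 13.6 M·min for eta and 2.50 M·min for zeta. Running the logarithm straight through temperature gives, at 70 °C, 6.30 M·min. This is the peak dose, [B] times time at the mono adduct maximum. Divide by [B] for the peak time. Heights go the same way, with reagent ignored, so they run low.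

| Flask | Peak time | Powers of ten past peak | Peak height |
|---|---|---|---|
| Saturday's | 2.01 min | 0.997 | 16.6 % |
| Sunday's | 9.39 min | 0.329 | 8.98 % |
| Tuesday's | 43.8 min | −0.340 | 4.85 % |

Sunday's and Tuesday's lie on opposite sides of their peaks, so height parts them, and Sunday's peak is higher. Zeta's tail kept 80.0 % over 2.00 peak times. Carried on, that leaves 6.14 % in Saturday's and 7.92 % in Sunday's, so I commit to Sunday's.

The forecast names Saturday's, with 10.5 %, 6.8 % and 3.7 % for Saturday's, Sunday's and Tuesday's, on the ground that “hotter runs hold more mono”.

The flasks give 7.37 %, 12.2 % and 6.30 % in that order, and Sunday's leads.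

    starting material + reagent → mono adduct + released group (k = 9.80 × 10⁻⁴ M⁻¹ s⁻¹, Ea = 91.0 kJ mol⁻¹)
    reagent + mono adduct → double product + released group (k = 0.00110 M⁻¹ s⁻¹, Ea = 79.0 kJ mol⁻¹)
    reagent + double product → tris adduct + released group (k = 6.50 × 10⁻⁴ M⁻¹ s⁻¹, Ea = 71.0 kJ mol⁻¹)
    mono adduct ⇌ isomer of the product (K = 1.50, k = 6.30 × 10⁻⁵ s⁻¹, Ea = 108 kJ mol⁻¹, ΔH = −23.0 kJ mol⁻¹)
    starting material + mono adduct → side product (k = 0.00400 M⁻¹ s⁻¹, Ea = 58.0 kJ mol⁻¹)
    (constants at 70 °C)

In Sunday's, mono adduct is made 1.34 times as fast as it is used at 6.47 min and 0.843 times at 20.0 min, so its peak lies between those times, where the reckoned 9.39 min stands. Saturday's run, with the path from starting material and mono adduct to side product struck out, ends at 28.1 % instead of 7.37 %, so that path is part of its tail. For the neighbour of Sunday's with 0.17 M of reagent, the peak dose puts the peak at 37.0 min, later than the stop. That flask gives 3.75 % mono adduct, with 79 % of its starting material left, and at the stop its first step makes mono adduct 0.892 times as fast as the paths to side product and double product use it, slower than they do, so this flask is already past its peak and the reckoned time fails here: the rate of the path to side product holds starting material, not reagent.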